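Read the tails of these runs first.

| setting | red | violet | ochre |
|---|---|---|---|
| starting material | 0.800 M | 0.400 M | 2.40 M |
| partner | 0.640 M | 0.640 M | 1.90 M |
| catalyst | 0.0160 M | 0.0160 M | 0.0160 M |
| time |  |  | 160 min |

| run | time / min | [target] / M |
|---|---|---|
| red run | 9.1 | 0.1696 |
| red run | 28 | 0.3165 |
| red run | 53 | 0.3945 |
| red run | 84 | 0.4393 |
| red run | 120 | 0.4596 |
| red run | 160 | 0.4736 |
| violet run | 9.1 | 0.0914 |
| violet run | 28 | 0.1788 |
| violet run | 53 | 0.2372 |
| violet run | 84 | 0.2772 |
| violet run | 120 | 0.3004 |
| violet run | 160 | 0.3143 |

(each reading ± 0.002 M)

* order of the initial rate in [starting material], near the charge of the red run, the rate being that where two percent of its starting material are target (one fixed amount of target, the same in the runs compared)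
* target in the ochre run at 160 min, as a share of the starting material charged

- Overall: starting material + partner -> target, with catalyst as catalyst.
- Constant volume, constant temperature.
- A reading of a species includes what of it is bound.
- "The second partner" is partner.
- An order is taken over about fifteen percent of the charge, up and down.

Late in the red flask, between the last two readings, target rises by 2.19% of the partner charged, though on paper 27.1% of that partner remains. Divide the rate by the amounts on paper and you get 0.00605 /M/min, against 0.0469 /M/min up to the first reading. The violet flask's first reading gives 0.0477 /M/min, so I read the early order in starting material as close to one.

There are two ways to the ochre flask. The first assumes that every partner leaving becomes target. Partner is the limiting reagent there, at 79.2% of the starting material, and the early constant gives it a time scale of 8.88 min, shorter than 160 min, so this way ends near that ceiling.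

The second way scales the red flask. The ochre charges are 3.00 and 2.97 times the red ones. I assume that what makes target and whatever else consumes partner both grow as the square of the charge, which these runs cannot test, since both hold the same partner charge. Shares then repeat on a faster clock, and red's last reading answers to 53.3 min in the ochre flask, earlier than 160 min. What carries over is the red flask's 74.0%, the partner yield, target as a share of the partner charged. It gives 58.6% of the starting material. But the ochre time of 160 min answers to 480 min in red, past red's last reading, and red was still gaining 2.19% of its partner charge over its last interval, so this figure leans low.

The ways part, so test the first on red. At 0.0469 /M/min, the late rate needs only 3.49% of the partner, not 27.1%. If that constant holds late, partner has left without becoming target and the first way cheats, so I commit to about 58.6%.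

The forecast says an order of 0.9 and 65% for the ochre flask, higher than my figure, and of the late flattening it says: “The data do not separate these cleanly.”

The order comes to 0.96, and the ochre flask gives 59.0% of its starting material at 160 min.

    catalyst + starting material ⇌ catalyst-substrate complex, settled at all times (0.2170 /M)
    catalyst-substrate complex + partner → target + catalyst (8.280 /M/min)
    starting material + partner → target (0.02622 /M/min)
    2 partner → lost reagent (0.01704 /M/min)

A fit of the main steps alone gives the ochre flask 77.6%. The partner yield of the ochre flask at 160 min comes to 74.5%, beside 74.0% at red's last reading. The violet flask, charged with 0.625 of starting material per partner, reads 49.1% at 160 min.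

The data are calculated with constants of no real substance; noise was put on by code.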